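One equivalent of X serves one exchange on one G, so two equivalents carry G through L to D, releasing J each time.

all flasks: G 10 mM

| charge | X | J | remark | time |
|---|---|---|---|---|
| Sunday's | 1.4 equiv | 2 equiv | run made earlier |  |
| Tuesday's | 4.8 equiv | 2 equiv | run made earlier |  |
| alpha | 1.20 equiv | 2.00 equiv |  | 2.0 h |
| delta | 2.00 equiv | 2.00 equiv |  | 2.0 h |
| zeta | 3.00 equiv | 2.00 equiv |  | 2.0 h |

| run | time / min | D / % | L / % |
|---|---|---|---|
| Sunday's | 5.00 | 9.7 | 8.1 |
| Sunday's | 8.00 | 15.8 | 9.2 |
| Sunday's | 12.0 | 23.1 | 8.4 |
| Sunday's | 20.0 | 33.3 | 6.6 |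
| Sunday's | 40.0 | 44.4 | 4.3 |
| Sunday's | 60.0 | 49.7 | 2.6 |
| Tuesday's | 4.00 | 33.0 | 8.2 |
| Tuesday's | 12.0 | 71.1 | 3.3 |
| Tuesday's | 20.0 | 84.9 | 1.3 |
| Tuesday's | 30.0 | 91.1 | 0.4 |
| Tuesday's | 50.0 | 94.6 | 0.4 |
| Tuesday's | 60.0 | 95.1 | 0 |

(each reading ± 0.5 percentage points)



1. how much D is there at the end, in percent of the G charged: for each flask in turn (alpha, delta, zeta)

What puzzled me was Tuesday's run: it held 4.8 equiv of X, yet at 60.0 min D stood at 95.1% with L at 0%, and D had been 94.6% at 50.0 min. So 4.90% of the charge stood in neither D nor L, in a run whose D had almost stopped rising, with X to spare.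

L stayed small, with no reading above 9.2% in Sunday's run, so I treated it as short-lived and asked how each L ended. I supposed that it went on with X, a pseudo-first-order step at any given X, or leaked away without X. The share going on is then X/(X + s), where s is the even-split level, the equivalents of X at which L leaks as fast as it goes on to D.

I took that part of Tuesday's run as the leak. Midway through that run I put X near 3.80 equiv, so the reading gave s = 0.196 equiv. At its charge, delta would therefore send 91.1% of its L on to D, and less as X fell. This rule gave me shares, not totals.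

The forecast gave 46%, 67.5% and 85%, on a different ground: “Better is a rate that decays with time”.

The flasks gave 46.3%, 76.3% and 91.0%, so the forecast held in alpha and stood low in delta and zeta.

    G + X → J + L (k = 3.20 L mol⁻¹ min⁻¹)
    L + X → J + D (k = 24.0 L mol⁻¹ min⁻¹)
    L → E (k = 0.0410 min⁻¹)

In delta at 2.00 h, X stood at 0.322 equiv, so my s sent 62.2% of new L on to D. The main reason for the height of D in delta was the difference between the rate constants of the two exchanges: the same flask without that difference gives 43.1% of D, against 76.3% as it stands.

The runs are simulated with constants of no real substance, and the scatter is random.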